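**Retrosynthetic overview**
- The strategy rests on the C12 hydroperoxy carbon that carries the cross-conjugated buta-1,3-dien-2-yl unit C16=C13–C14=C15. Both terminal CH2 groups (C15, C16) are removed as one ethylene, leaving a C13≡C14 terminal alkyne with C12 as a masked propargylic peroxide (ethylene–alkyne enyne cross-metathesis; no ring is formed).
- The C12–OO bond is traced to SN2 displacement (inversion) of a (12S)-propargylic mesylate. The mesylate comes from catalyst-controlled transfer hydrogenation of a 12-ynone, made by (trimethylsilyl)acetylide opening of an 8α,12-lactone. O8 is silylated before C12 is activated, because a free 8-OH would close an 8,12-ether.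
- The ring B oxygens (6β-OH, 7β-O, 8α-O) come from a 7-en-6-one: α-face epoxidation, α-face hydride reduction, then CO2-mediated carbonate opening of the epoxide at C7 with inversion while the lactone re-closes on O8.
- Rings A and B with C5, C9 and C10 are bought as (+)-sclareolide. No ring is built; ring B is only oxidised through a temporary 7,8-epoxide and a temporary 6,7-cyclic carbonate.

Key step: step 18

Remark: labdane numbering is used (C12 = former lactone carbonyl, C13/C14 from the acetylene, C15/C16 from ethylene). The (S,S)-ligand → 12S sense of step 12 is assumed by analogy with simple alkynyl ketones, and 2-methoxyprop-2-yl hydroperoxide is not a stock item, so it is made in step 14.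

**Route**

Step 1
Reactants: 1 (+)-sclareolide
Product: 3 methyl 8α-hydroxy-13,14,15,16-tetranorlabdan-12-oate, via potassium 8α-hydroxy carboxylate 2 (not isolated)
Conditions: KOH, MeOH/H2O, reflux; evaporate to dryness; MeI, DMF, rt
Reagents that add atoms: potassium hydroxide [K+].[OH-]; iodomethane CI
Why: Saponification of the γ-lactone followed by O-alkylation of the dry carboxylate gives the hydroxy ester without an acidic stage that would re-close the lactone; no stereocentre is touched.

Step 2
Reactants: 3 methyl 8α-hydroxy-13,14,15,16-tetranorlabdan-12-oate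
Product: 4 methyl 13,14,15,16-tetranorlabd-8(17)-en-12-oate
Conditions: SOCl2, pyridine, CH2Cl2, −78 °C to 0 °C
Reagents that add atoms: none
Why: E2 elimination of the chlorosulfite of the equatorial 8α-alcohol, for which only the C17 methyl hydrogens are antiperiplanar, should give mainly the exocyclic alkene, with some 7-ene 5 that is carried along in the crude mixture.

Step 3
Reactants: 4 methyl 13,14,15,16-tetranorlabd-8(17)-en-12-oate (crude, with some 5)
Product: 5 methyl 13,14,15,16-tetranorlabd-7-en-12-oate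
Conditions: RhCl3·3H2O (cat.), MeOH–toluene, 70 °C; chromatography on AgNO3–SiO2
Reagents that add atoms: none
Why: Rhodium hydride addition–elimination moves the exocyclic double bond into the ring to the trisubstituted 7-position (metal-hydride olefin isomerisation), and further migration to the 8(9)-position needs addition to a trisubstituted alkene and should be slow, so C9 is kept.

Step 4
Reactants: 5 methyl 13,14,15,16-tetranorlabd-7-en-12-oate
Product: 6 methyl 6-oxo-13,14,15,16-tetranorlabd-7-en-12-oate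
Conditions: CrO3, 3,5-dimethylpyrazole, CH2Cl2, −20 °C
Reagents that add atoms: chromium trioxide O=[Cr](=O)=O
Why: Chromium-mediated allylic oxidation attacks the only allylic methylene (C6) and gives the conjugated 7-en-6-one, as is usual for drim-7-enes.

Step 5
Reactants: 6 methyl 6-oxo-13,14,15,16-tetranorlabd-7-en-12-oate
Product: 7 methyl 7α,8α-epoxy-6-oxo-13,14,15,16-tetranorlabdan-12-oate
Conditions: 30% H2O2, NaOH (cat.), MeOH, 0 °C to rt
Reagents that add atoms: hydrogen peroxide OO
Why: Weitz–Scheffer nucleophilic epoxidation, in which hydroperoxide adds to C8 from the α face because β-face approach is 1,3-diaxial to the C10 methyl, sets 8α-O with 8β-methyl and the 7α C–O bond; the equatorial C9 side chain is the thermodynamic epimer, so reversible γ-enolisation is harmless.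

Step 6
Reactants: 7 methyl 7α,8α-epoxy-6-oxo-13,14,15,16-tetranorlabdan-12-oate
Product: 8 methyl 7α,8α-epoxy-6β-hydroxy-13,14,15,16-tetranorlabdan-12-oate
Conditions: NaBH4, MeOH, −20 °C
Reagents that add atoms: none
Why: Borohydride reduction from the α face, the β face of C6 being screened by the syn-axial C4 and C10 methyls, should give the axial 6β-alcohol while the ester and epoxide survive.

Step 7
Reactants: 8 methyl 7α,8α-epoxy-6β-hydroxy-13,14,15,16-tetranorlabdan-12-oate
Product: 10 6β,7β-(carbonyldioxy)-13,14,15,16-tetranorlabdan-12,8α-olide, via hydroxy carbonate ester 9 (not isolated)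
Conditions: CO2 (1 atm), Cs2CO3, 3 Å MS, DMF, 45 °C; then PPTS (cat.), toluene, 60 °C
Reagents that add atoms: carbon dioxide O=C=O
Why: The cesium 6β-alkoxide captures CO2 and the carbonate oxygen opens the epoxide 5-exo at C7 anti to the C7–O bond (CO2/Cs2CO3 conversion of 2,3-epoxy alcohols to hydroxy carbonates), which inverts C7 to 7β-O in a cis-fused carbonate, after which the released 8α-alkoxide lactonises on the ester.

Step 8
Reactants: 10 6β,7β-(carbonyldioxy)-13,14,15,16-tetranorlabdan-12,8α-olide
Product: 12 6β,7β-dihydroxy-13,14,15,16-tetranorlabdan-12,8α-olide, via triol methyl ester 11 (not isolated)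
Conditions: K2CO3, MeOH, rt; then PPTS (cat.), toluene, 50 °C
Reagents that add atoms: none
Why: Base methanolysis removes the strained cyclic carbonate as dimethyl carbonate, and any lactone opened to the hydroxy ester re-closes under mild acid, as tertiary γ-hydroxy esters of this type do.

Step 9
Reactants: 12 6β,7β-dihydroxy-13,14,15,16-tetranorlabdan-12,8α-olide
Product: 13 6β-hydroxy-7β-(triethylsilyloxy)-13,14,15,16-tetranorlabdan-12,8α-olide
Conditions: TESCl, imidazole, DMF, 0 °C
Reagents that add atoms: chlorotriethylsilane CC[Si](Cl)(CC)CC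
Why: Selective silylation of the equatorial 7β-OH, since the axial 6β-OH is syn-axial to three methyl groups (C4β, C10, C8β) and is the least reactive hydroxyl of the series.

Step 10
Reactants: 13 6β-hydroxy-7β-(triethylsilyloxy)-13,14,15,16-tetranorlabdan-12,8α-olide; 14 (trimethylsilyl)acetylene
Product: 16 6β,8α-dihydroxy-7β-(triethylsilyloxy)-14-(trimethylsilyl)-15,16-dinorlabd-13-yn-12-one, via lithium (trimethylsilyl)acetylide 15 (not isolated)
Conditions: n-BuLi, THF, −78 °C (3 equiv of acetylide); add 13, −78 to −40 °C; NH4Cl (aq) at −78 °C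
Reagents that add atoms: none
Why: Acetylide addition to the lactone stops at the lithium hemiketal, which collapses on quench to the hydroxy ynone (single addition of alkynyllithium to a lactone); one equivalent only deprotonates the 6-OH.

Step 11
Reactants: 16 6β,8α-dihydroxy-7β-(triethylsilyloxy)-14-(trimethylsilyl)-15,16-dinorlabd-13-yn-12-one
Product: 17 6β-hydroxy-7β,8α-bis(triethylsilyloxy)-14-(trimethylsilyl)-15,16-dinorlabd-13-yn-12-one
Conditions: TESOTf (1.3 equiv), 2,6-lutidine, CH2Cl2, −78 to −40 °C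
Reagents that add atoms: triethylsilyl trifluoromethanesulfonate CC[Si](CC)(CC)OS(=O)(=O)C(F)(F)F
Why: Silyl triflate silylation of the tertiary 8α-OH at low temperature (no enol silylation, 6β-OH too hindered) blocks the O8 that would otherwise displace any C12 leaving group to give an 8,12-tetrahydrofuran, and also prevents hemiketal formation with the ketone.

Step 12
Reactants: 17 6β-hydroxy-7β,8α-bis(triethylsilyloxy)-14-(trimethylsilyl)-15,16-dinorlabd-13-yn-12-one
Product: 18 (12S)-7β,8α-bis(triethylsilyloxy)-14-(trimethylsilyl)-15,16-dinorlabd-13-yne-6β,12-diol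
Conditions: RuCl[(S,S)-TsDPEN](p-cymene) (cat.), KOH (cat.), iPrOH, rt
Reagents that add atoms: none
Why: Noyori asymmetric transfer hydrogenation, in which the alkynyl group takes the place of the aryl group in the six-membered hydride-transfer transition state, so the (S,S)-ligand should deliver the 12S carbinol under catalyst control.

Step 13
Reactants: 18 (12S)-7β,8α-bis(triethylsilyloxy)-14-(trimethylsilyl)-15,16-dinorlabd-13-yne-6β,12-diol
Product: 19 (12S)-6β-hydroxy-7β,8α-bis(triethylsilyloxy)-14-(trimethylsilyl)-15,16-dinorlabd-13-yn-12-yl methanesulfonate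
Conditions: MsCl (1.1 equiv), Et3N, CH2Cl2, −40 °C
Reagents that add atoms: methanesulfonyl chloride CS(=O)(=O)Cl
Why: Sulfonylation of the unhindered secondary propargylic alcohol with retention at C12; the 6β-OH does not compete and O8 is silylated.

Step 14
Reactants: 20 2,3-dimethylbut-2-ene
Product: 22 2-methoxyprop-2-yl hydroperoxide, via acetone O-oxide 21 (not isolated)
Conditions: O3, MeOH/CH2Cl2, −78 °C; N2 purge; used as a solution
Reagents that add atoms: ozone [O-][O+]=O; methanol CO
Why: Ozonolysis in methanol, the Criegee carbonyl oxide being trapped by the solvent to give the α-methoxy hydroperoxide together with acetone.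

Step 15
Reactants: 19 (12S)-propargylic methanesulfonate; 22 2-methoxyprop-2-yl hydroperoxide
Product: 24 (12R)-12-[(2-methoxyprop-2-yl)peroxy]-7β,8α-bis(triethylsilyloxy)-14-(trimethylsilyl)-15,16-dinorlabd-13-yn-6β-ol, via cesium 2-methoxyprop-2-yl peroxide 23 (not isolated)
Conditions: 22 (1.5 equiv), CsOH·H2O (1.2 equiv), DMF, 0 °C; add 19, 0 °C to rt
Reagents that add atoms: none
Why: SN2 alkylation of the peroxide anion by a secondary sulfonate inverts C12 (12S to 12R) and gives the peroxyketal directly, the linear silylalkyne activating the centre without hindering it; any C-desilylated material converges in step 16.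

Step 16
Reactants: 24 (12R)-12-[(2-methoxyprop-2-yl)peroxy]-7β,8α-bis(triethylsilyloxy)-14-(trimethylsilyl)-15,16-dinorlabd-13-yn-6β-ol
Product: 25 (12R)-12-[(2-methoxyprop-2-yl)peroxy]-15,16-dinorlabd-13-yne-6β,7β,8α-triol
Conditions: TBAF, AcOH (1:1), THF, 0 °C to rt
Reagents that add atoms: none
Why: Buffered fluoride cleaves the C–Si bond of the alkyne and both triethylsilyl ethers, while the base-stable peroxyketal has no O–H and buffering limits base-induced fragmentation at the propargylic C–H.

Step 17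
Reactants: 25 (12R)-12-[(2-methoxyprop-2-yl)peroxy]-15,16-dinorlabd-13-yne-6β,7β,8α-triol
Product: 26 (12R)-7β-acetoxy-12-[(2-methoxyprop-2-yl)peroxy]-15,16-dinorlabd-13-yne-6β,8α-diol
Conditions: Ac2O (1.2 equiv), pyridine, DMAP (cat.), CH2Cl2, 0 °C
Reagents that add atoms: acetic anhydride CC(=O)OC(C)=O
Why: Selective acylation of the equatorial secondary 7β-OH over the hindered axial 6β-OH and the tertiary 8α-OH, under conditions too weakly basic for acetyl migration.

Step 18
Reactants: 26 (12R)-7β-acetoxy-12-[(2-methoxyprop-2-yl)peroxy]-15,16-dinorlabd-13-yne-6β,8α-diol; 27 ethylene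
Product: 28 (12R)-7β-acetoxy-12-[(2-methoxyprop-2-yl)peroxy]labda-13(16),14-diene-6β,8α-diol
Conditions: second-generation Hoveyda–Grubbs catalyst RuCl2(H2IMes)(=CH-C6H4-2-OiPr) (10 mol %), ethylene (1–4 atm), toluene, 40 °C
Reagents that add atoms: none
Why: The ruthenium methylidene adds across the C13≡C14 triple bond to a ruthenacyclobutene that opens to a vinylcarbene, and ethylene turns this over to release the 2-substituted 1,3-diene and regenerate the methylidene, so one ethylene supplies both C15 and C16 and the C13=C16 and C14=C15 double bonds form. The closest known reaction is the ethylene–alkyne enyne cross-metathesis of terminal alkynes that carry a propargylic oxygen substituent. No ring closes and no stereocentre is created; no bond to C12 is made or broken, so the 12R configuration fixed in step 15 passes unchanged into the product. The step needs chemoselectivity: the carbene must react only at the alkyne and leave the O–O bond, the acetate and the two free hydroxyls alone. This should be secured by the terminal, unhindered alkyne, by the peroxide being a ketal-masked dialkyl peroxide without O–H, and by a catalyst that carries no phosphine able to reduce the peroxide. Excess ethylene should suppress alkyne oligomerisation and secondary metathesis of the diene.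

Step 19
Reactants: 28 (12R)-7β-acetoxy-12-[(2-methoxyprop-2-yl)peroxy]labda-13(16),14-diene-6β,8α-diol
Product: 29 (12R)-7β-acetoxy-12-hydroperoxylabda-13(16),14-diene-6β,8α-diol (CNP0356983.1)
Conditions: AcOH/THF/H2O, rt
Reagents that add atoms: none
Why: Mild acid hydrolysis of the peroxyketal frees the hydroperoxide (with acetone and methanol) under conditions that should leave the acetate, the diene and the tertiary alcohol untouched.

**Compound list**
1 | (+)-sclareolide | O=C3C[C@H]1[C@](C)(O3)CC[C@H]2C(C)(C)CCC[C@@]21C | starting material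
2 | potassium 8α-hydroxy-13,14,15,16-tetranorlabdan-12-oate (not isolated) | [K+].[O-]C(=O)C[C@H]1[C@](C)(O)CC[C@H]2C(C)(C)CCC[C@@]21C | intermediate
3 | methyl 8α-hydroxy-13,14,15,16-tetranorlabdan-12-oate | COC(=O)C[C@H]1[C@](C)(O)CC[C@H]2C(C)(C)CCC[C@@]21C | intermediate
4 | methyl 13,14,15,16-tetranorlabd-8(17)-en-12-oate | COC(=O)C[C@H]1C(=C)CC[C@H]2C(C)(C)CCC[C@@]21C | intermediate
5 | methyl 13,14,15,16-tetranorlabd-7-en-12-oate | COC(=O)C[C@H]1C(C)=CC[C@H]2C(C)(C)CCC[C@@]21C | intermediate
6 | methyl 6-oxo-13,14,15,16-tetranorlabd-7-en-12-oate | COC(=O)C[C@H]1C(C)=CC(=O)[C@H]2C(C)(C)CCC[C@@]21C | intermediate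
7 | methyl 7α,8α-epoxy-6-oxo-13,14,15,16-tetranorlabdan-12-oate | COC(=O)C[C@H]1[C@]3(C)O[C@@H]3C(=O)[C@H]2C(C)(C)CCC[C@@]21C | intermediate
8 | methyl 7α,8α-epoxy-6β-hydroxy-13,14,15,16-tetranorlabdan-12-oate | COC(=O)C[C@H]1[C@]3(C)O[C@@H]3[C@@H](O)[C@H]2C(C)(C)CCC[C@@]21C | intermediate
9 | methyl 6β,7β-(carbonyldioxy)-8α-hydroxy-13,14,15,16-tetranorlabdan-12-oate (not isolated) | COC(=O)C[C@H]1[C@](C)(O)[C@H]3OC(=O)O[C@H]3[C@H]2C(C)(C)CCC[C@@]21C | intermediate
10 | 6β,7β-(carbonyldioxy)-13,14,15,16-tetranorlabdan-12,8α-olide | O=C4C[C@H]1[C@](C)(O4)[C@H]3OC(=O)O[C@H]3[C@H]2C(C)(C)CCC[C@@]21C | intermediate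
11 | methyl 6β,7β,8α-trihydroxy-13,14,15,16-tetranorlabdan-12-oate (not isolated) | COC(=O)C[C@H]1[C@](C)(O)[C@@H](O)[C@@H](O)[C@H]2C(C)(C)CCC[C@@]21C | intermediate
12 | 6β,7β-dihydroxy-13,14,15,16-tetranorlabdan-12,8α-olide | O=C3C[C@H]1[C@](C)(O3)[C@@H](O)[C@@H](O)[C@H]2C(C)(C)CCC[C@@]21C | intermediate
13 | 6β-hydroxy-7β-(triethylsilyloxy)-13,14,15,16-tetranorlabdan-12,8α-olide | O=C3C[C@H]1[C@](C)(O3)[C@@H](O[Si](CC)(CC)CC)[C@@H](O)[C@H]2C(C)(C)CCC[C@@]21C | intermediate
14 | (trimethylsilyl)acetylene | C#C[Si](C)(C)C | starting material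
15 | lithium (trimethylsilyl)acetylide (not isolated) | [Li]C#C[Si](C)(C)C | intermediate
16 | 6β,8α-dihydroxy-7β-(triethylsilyloxy)-14-(trimethylsilyl)-15,16-dinorlabd-13-yn-12-one | C[Si](C)(C)C#CC(=O)C[C@H]1[C@](C)(O)[C@@H](O[Si](CC)(CC)CC)[C@@H](O)[C@H]2C(C)(C)CCC[C@@]21C | intermediate
17 | 6β-hydroxy-7β,8α-bis(triethylsilyloxy)-14-(trimethylsilyl)-15,16-dinorlabd-13-yn-12-one | C[Si](C)(C)C#CC(=O)C[C@H]1[C@](C)(O[Si](CC)(CC)CC)[C@@H](O[Si](CC)(CC)CC)[C@@H](O)[C@H]2C(C)(C)CCC[C@@]21C | intermediate
18 | (12S)-7β,8α-bis(triethylsilyloxy)-14-(trimethylsilyl)-15,16-dinorlabd-13-yne-6β,12-diol | C[Si](C)(C)C#C[C@H](C[C@H]1[C@](C)(O[Si](CC)(CC)CC)[C@@H](O[Si](CC)(CC)CC)[C@@H](O)[C@H]2C(C)(C)CCC[C@@]21C)O | intermediate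
19 | (12S)-6β-hydroxy-7β,8α-bis(triethylsilyloxy)-14-(trimethylsilyl)-15,16-dinorlabd-13-yn-12-yl methanesulfonate | C[Si](C)(C)C#C[C@H](C[C@H]1[C@](C)(O[Si](CC)(CC)CC)[C@@H](O[Si](CC)(CC)CC)[C@@H](O)[C@H]2C(C)(C)CCC[C@@]21C)OS(C)(=O)=O | intermediate
20 | 2,3-dimethylbut-2-ene | CC(C)=C(C)C | starting material
21 | acetone O-oxide (not isolated) | CC(C)=[O+][O-] | intermediate
22 | 2-methoxyprop-2-yl hydroperoxide | COC(C)(C)OO | intermediate
23 | cesium 2-methoxyprop-2-yl peroxide (not isolated) | [Cs+].COC(C)(C)O[O-] | intermediate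
24 | (12R)-12-[(2-methoxyprop-2-yl)peroxy]-7β,8α-bis(triethylsilyloxy)-14-(trimethylsilyl)-15,16-dinorlabd-13-yn-6β-ol | C[Si](C)(C)C#C[C@@H](C[C@H]1[C@](C)(O[Si](CC)(CC)CC)[C@@H](O[Si](CC)(CC)CC)[C@@H](O)[C@H]2C(C)(C)CCC[C@@]21C)OOC(C)(C)OC | intermediate
25 | (12R)-12-[(2-methoxyprop-2-yl)peroxy]-15,16-dinorlabd-13-yne-6β,7β,8α-triol | C#C[C@@H](C[C@H]1[C@](C)(O)[C@@H](O)[C@@H](O)[C@H]2C(C)(C)CCC[C@@]21C)OOC(C)(C)OC | intermediate
26 | (12R)-7β-acetoxy-12-[(2-methoxyprop-2-yl)peroxy]-15,16-dinorlabd-13-yne-6β,8α-diol | C#C[C@@H](C[C@H]1[C@](C)(O)[C@@H](OC(C)=O)[C@@H](O)[C@H]2C(C)(C)CCC[C@@]21C)OOC(C)(C)OC | intermediate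
27 | ethylene | C=C | starting material
28 | (12R)-7β-acetoxy-12-[(2-methoxyprop-2-yl)peroxy]labda-13(16),14-diene-6β,8α-diol | C=CC(=C)[C@@H](C[C@H]1[C@](C)(O)[C@@H](OC(C)=O)[C@@H](O)[C@H]2C(C)(C)CCC[C@@]21C)OOC(C)(C)OC | intermediate
29 | (12R)-7β-acetoxy-12-hydroperoxylabda-13(16),14-diene-6β,8α-diol (CNP0356983.1) | C=CC(=C)[C@@H](C[C@H]1[C@](C)(O)[C@@H](OC(C)=O)[C@@H](O)[C@H]2C(C)(C)CCC[C@@]21C)OO | target

**Step count**
Total: 19 steps. Longest linear sequence: 18 steps (steps 1–13 and 15–19 from sclareolide); step 14 is a one-step side branch.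

**Steps most likely to fail**

1. Step 18 (enyne metathesis). The carbene may be destroyed by the O–O bond, or the vinylcarbene may be held by chelation to the peroxy and ketal oxygens, so that turnover stops; alkyne oligomerisation may compete. Fallback: build the diene by cross-coupling instead of metathesis, setting out from 26 and returning at 28. Markovnikov hydrosilylation of the terminal alkyne ([Cp*Ru(MeCN)3]PF6 cat., Et3SiH, CH2Cl2, 0 °C) should give the 13-(triethylsilyl)-13-ene F1. Iododesilylation (N-iodosuccinimide, 2,6-lutidine, hexafluoroisopropanol/CH2Cl2, 0 °C) should give the 13-iodo-13-ene F2. Stille coupling of F2 with tributyl(vinyl)stannane (Pd2(dba)3 as the zerovalent palladium source, AsPh3, CuI, DMF, rt, no phosphine) then gives 28.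

2. Step 15 (peroxide SN2). Elimination to the conjugated enyne, SN2′ attack at the alkyne terminus, base-induced fragmentation of the product peroxide at its propargylic C–H, or partial ionisation that erodes the inversion may take over. Fallback: form the C12–OO bond by radical hydroperoxysilylation instead of substitution, setting out from 19 and returning at 25. Elimination with DBU (toluene, 60 °C) gives the (11E)-11-en-13-yne F3. Isayama–Mukaiyama peroxidation (Co(thd)2, i.e. cobalt bis(2,2,6,6-tetramethylheptane-3,5-dionate), cat., O2, Et3SiH, 1,2-dichloroethane, rt) places the triethylsilylperoxy group at the propargylic C12; both C12 epimers are expected, and the 12R epimer F4 is separated by chromatography. K2CO3/MeOH at 0 °C removes the peroxy-silyl and alkynyl-silyl groups to give the hydroperoxide F5. 2-Methoxypropene with PPTS (cat.) in CH2Cl2 at 0 °C masks it as the peroxyketal F6, and buffered TBAF/AcOH gives 25.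

3. Step 7 (carbonate opening of the epoxide). Attack at C7 needs a non-diaxial trajectory and may stall, the carbonate oxygen may instead attack the tertiary C8 to give a 6,8-bridged carbonate, or lactonisation may stay incomplete. Fallback: invert C7 by oxidation and reduction, setting out from 8 and returning at 12. Base-induced Payne rearrangement with in situ lactonisation (KOtBu cat., THF, 0 °C to rt) should give the 6β,7β-epoxy lactone F7. Acid-catalysed trans-diaxial hydrolysis (HClO4 cat., THF/H2O) gives the 6β,7α-diol lactone F8. Selective oxidation of the accessible axial 7α-OH (Dess–Martin periodinane, NaHCO3, CH2Cl2, 0 °C) gives the 6β-hydroxy-7-ketone F9, and NaBH4 (MeOH, −40 °C), attacking from the α face, gives the equatorial 7β-alcohol 12.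

**Further compounds**
F1 | step 18 | (12R)-7β-acetoxy-12-[(2-methoxyprop-2-yl)peroxy]-13-(triethylsilyl)-15,16-dinorlabd-13-ene-6β,8α-diol | C=C([Si](CC)(CC)CC)[C@@H](C[C@H]1[C@](C)(O)[C@@H](OC(C)=O)[C@@H](O)[C@H]2C(C)(C)CCC[C@@]21C)OOC(C)(C)OC
F2 | step 18 | (12R)-7β-acetoxy-13-iodo-12-[(2-methoxyprop-2-yl)peroxy]-15,16-dinorlabd-13-ene-6β,8α-diol | C=C(I)[C@@H](C[C@H]1[C@](C)(O)[C@@H](OC(C)=O)[C@@H](O)[C@H]2C(C)(C)CCC[C@@]21C)OOC(C)(C)OC
F3 | step 15 | (11E)-7β,8α-bis(triethylsilyloxy)-14-(trimethylsilyl)-15,16-dinorlabd-11-en-13-yn-6β-ol | C[Si](C)(C)C#C/C=C/[C@H]1[C@](C)(O[Si](CC)(CC)CC)[C@@H](O[Si](CC)(CC)CC)[C@@H](O)[C@H]2C(C)(C)CCC[C@@]21C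
F4 | step 15 | (12R)-7β,8α-bis(triethylsilyloxy)-12-(triethylsilylperoxy)-14-(trimethylsilyl)-15,16-dinorlabd-13-yn-6β-ol | C[Si](C)(C)C#C[C@@H](C[C@H]1[C@](C)(O[Si](CC)(CC)CC)[C@@H](O[Si](CC)(CC)CC)[C@@H](O)[C@H]2C(C)(C)CCC[C@@]21C)OO[Si](CC)(CC)CC
F5 | step 15 | (12R)-12-hydroperoxy-7β,8α-bis(triethylsilyloxy)-15,16-dinorlabd-13-yn-6β-ol | C#C[C@@H](C[C@H]1[C@](C)(O[Si](CC)(CC)CC)[C@@H](O[Si](CC)(CC)CC)[C@@H](O)[C@H]2C(C)(C)CCC[C@@]21C)OO
F6 | step 15 | (12R)-12-[(2-methoxyprop-2-yl)peroxy]-7β,8α-bis(triethylsilyloxy)-15,16-dinorlabd-13-yn-6β-ol | C#C[C@@H](C[C@H]1[C@](C)(O[Si](CC)(CC)CC)[C@@H](O[Si](CC)(CC)CC)[C@@H](O)[C@H]2C(C)(C)CCC[C@@]21C)OOC(C)(C)OC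
F7 | step 7 | 6β,7β-epoxy-13,14,15,16-tetranorlabdan-12,8α-olide | O=C3C[C@H]1[C@](C)(O3)[C@H]4O[C@H]4[C@H]2C(C)(C)CCC[C@@]21C
F8 | step 7 | 6β,7α-dihydroxy-13,14,15,16-tetranorlabdan-12,8α-olide | O=C3C[C@H]1[C@](C)(O3)[C@H](O)[C@@H](O)[C@H]2C(C)(C)CCC[C@@]21C
F9 | step 7 | 6β-hydroxy-7-oxo-13,14,15,16-tetranorlabdan-12,8α-olide | O=C3C[C@H]1[C@](C)(O3)C(=O)[C@@H](O)[C@H]2C(C)(C)CCC[C@@]21C
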